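All runs were generated by integration on assumed constants; the scatter is artificial.

Time is what you have to spend: the larch flask gets 74 min, at the temperature of the earlier runs.

| flask | substrate | partner | catalyst | product | time |
|---|---|---|---|---|---|
| elm | 250 mM | 375 mM | 0.500 mM |  |  |
| alder | 150 mM | 275 mM | 0.500 mM |  |  |
| ash | 250 mM | 375 mM | 0.500 mM | 75.0 mM |  |
| birch | 250 mM | 750 mM | 0.500 mM |  |  |
| larch | 500 mM | 375 mM | 1.50 mM |  | 74 min |

- elm run (time / min: [product] / mM): 9.2: 35.7; 18: 67.3; 28: 102.2; 37: 132.5; 46: 158.7; 56: 184.3; 65: 204.6; 74: 220.9
- alder run (time / min: [product] / mM): 9.2: 28.4; 18: 57.4; 28: 85.3; 37: 104.0; 46: 121.7; 56: 130.6; 65: 140.1; 74: 147.0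
- ash run (time / min: [product] / mM): 9.2: 109.3; 18: 142.6; 28: 177.1; 37: 208.2; 46: 233.7; 56: 260.1; 65: 280.9; 74: 295.8
- birch run (time / min: [product] / mM): 9.2: 35.9; 18: 68.2; 28: 102.6; 37: 135.0; 46: 162.0; 56: 189.0; 65: 207.5; 74: 224.9

(scatter of a reading: 1 mM)

- how the opening rate goes with [partner] round the charge of the elm run: the exponent of the rate at two percent of substrate gone to product
- how the opening rate goes with [substrate] round the charge of the elm run: the exponent of the rate at two percent of substrate gone to product (one fixed amount of product, the same in the runs compared)
- the alder run starts with 100 mM less of substrate and of partner than the elm run, and with no product. Compared where both hold the same amount of substrate, once fifteen percent of what the alder run was charged with has turned into product, is the alder run faster, slower or alike (within a tenth)?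
- product in the larch run at 74 min, as a share of the substrate charged

- Overall: substrate + partner -> product, with catalyst as catalyst.
- Constant volume, constant temperature.
- The analysis sees a species whether free or bound.
- "The second partner" is partner.
- An order is taken over about fifteen percent of the charge, up and down.

Start with the larch charge. Each product takes one substrate and one partner, and larch holds 375 mM of partner against 500 mM of substrate. So partner is the limiting reagent, and product stops at this share of the substrate charge:

375 mM / 500 mM = 75.0 %

Can the catalyst get there in time? You need its turnover: product made per minute per unit of catalyst. At 74 min, elm reads 220.9 mM, and ash, charged with product, reads 221 mM beyond that charge. Birch, with twice the partner, reads 224.9 mM at that time. So I read turnover from elm, correcting for neither. Elm, alder, ash and birch all hold 0.500 mM of catalyst, so I assume turnover holds per unit of catalyst.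

First round, from elm's first reading:

35.7 mM / 9.2 min / 0.500 mM = 7.76 min⁻¹

Partner charge over turnover times larch catalyst:

375 mM / (7.76 min⁻¹ × 1.50 mM) = 32.2 min

This link is weak. Put the answer back in: by then larch is down to 125 mM of substrate, a quarter of its charge, and elm slows as its substrate falls. So go round again with elm's slope between 28 min and 46 min, where its substrate passes from 148 mM to 91.3 mM:

(158.7 mM − 102.2 mM) / (46 min − 28 min) / 0.500 mM = 6.28 min⁻¹

This is the working turnover, the elm slope per unit of catalyst round that substrate level. It is lower than the first figure. Then:

375 mM / (6.28 min⁻¹ × 1.50 mM) = 39.8 min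

That is shorter than 74 min, which leaves room for a slower tail at low partner, which no reading shows. I commit to 75.0 %.

The forecast gives 0.03 for partner, 0.22 for substrate, alike for the comparison and 75 % for larch. It says “Partner is limiting there”, with partner “consumed in about 35 min”; I reckoned 39.8 min.

The larch flask gives 75.0 %. The orders come to 0.041 in partner and 0.20 in substrate, and the alder comparison is alike. The apparent order in catalyst early in the elm run is 1.0.

    catalyst + substrate → catalyst-substrate complex (160.2 M⁻¹ min⁻¹)
    catalyst-substrate complex + partner → product + catalyst (516.0 M⁻¹ min⁻¹)
    catalyst + substrate ⇌ idle catalyst-substrate complex, settled at all times (15.80 M⁻¹)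

At 6.28 min⁻¹, the time reckoned for the larch partner charge is 53.8 % of its 74 min. In the alder run, 6.28 min⁻¹ on 0.500 mM of catalyst gives 11.9 min for a quarter of its substrate charge, and the alder run took 11.6 min.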